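**Strategy**

Everything rests on making ring B last, from an open chain. Ring B is a methyl salicylate whose C1 (CO2CH3) and C2 (OH) are the carbons of a malonate and whose C6–C5–C4(CH3)–C3 is a 3-methylbut-2-enoyl unit, with C6 carrying the ether oxygen to ring A. The precursor 12 is therefore a dimethyl 2-(1-aryloxy-3-methylbut-2-enylidene)malonate bearing the complete, protected ring A. In one operation a base-induced vinylogous Dieckmann condensation forms the C2–C3 bond, closes ring B and aromatises it to the hydrogen-bonded salicylate 14, so the hindered diaryl ether is never made by cross-coupling two arenes. Desilylation, palmitoylation and MOM removal finish the synthesis.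

Key step: step 9

Remark: ring B is numbered C1 (CO2CH3), C2 (OH), C3, C4 (CH3), C5, C6 (O–ring A); ring A is the benzylic ring. The target has no stereocentre and no stereogenic alkene, so no SMILES carries stereodescriptors.
Remark: compound 10 is drawn as the tricarbonyl tautomer but should exist mainly as the chelated enol.
Remark: ring A is taken from 2-hydroxy-4-methoxybenzaldehyde, whose aldehyde carbon already sits where the MOM-protected oxygen is needed, so no C–H oxidation of the arene is required.

**Route**

Step 1
Reactants: 1 2-hydroxy-4-methoxybenzaldehyde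
Product: 2 4-methoxy-2-(methoxymethoxy)benzaldehyde
Conditions: MOMCl, iPr2NEt, CH2Cl2, 0 °C to rt
Reagents that add atoms: chloromethyl methyl ether (MOMCl), COCCl
Why: Williamson-type O-alkylation of the phenol with the reactive α-chloro ether under amine base should give the MOM acetal, masking the oxygen that ends as the ring A hydroxyl.

Step 2
Reactants: 2 4-methoxy-2-(methoxymethoxy)benzaldehyde
Product: 4 4-methoxy-2-(methoxymethoxy)phenol, via 4-methoxy-2-(methoxymethoxy)phenyl formate 3 (not isolated)
Conditions: mCPBA, CH2Cl2, 0 °C to rt; aq. NaHCO3 wash; then K2CO3 (cat.), MeOH, rt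
Reagents that add atoms: 3-chloroperoxybenzoic acid (mCPBA), OOC(=O)c1cccc(Cl)c1
Why: Baeyer–Villiger oxidation of an ortho,para-dialkoxybenzaldehyde should proceed with aryl migration to formate 3, and its methanolysis after removal of the oxidant releases the phenol (para to OCH3) that later becomes the diaryl ether oxygen.

Step 3
Reactants: 4 4-methoxy-2-(methoxymethoxy)phenol
Product: 5 2-hydroxy-5-methoxy-3-(methoxymethoxy)benzaldehyde
Conditions: MgCl2 (anhydrous), Et3N, (CH2O)n, MeCN, reflux; then aq. NH4Cl
Reagents that add atoms: paraformaldehyde (as formaldehyde), C=O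
Why: The MgCl2-bound phenoxide should deliver formaldehyde only to the single free ortho position through a chelated transition state (Casiraghi–Skattebøl ortho-formylation), and the basic medium leaves the MOM acetal untouched.

Step 4
Reactants: 5 2-hydroxy-5-methoxy-3-(methoxymethoxy)benzaldehyde
Product: 6 2-(hydroxymethyl)-4-methoxy-6-(methoxymethoxy)phenol
Conditions: NaBH4, MeOH, 0 °C
Reagents that add atoms: none
Why: Hydride reduction of the aryl aldehyde with NaBH4 is fast and chemoselective and should give the salicyl alcohol without touching the acetal.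

Step 5
Reactants: 6 2-(hydroxymethyl)-4-methoxy-6-(methoxymethoxy)phenol
Product: 7 4-methoxy-2-(methoxymethoxy)-6-({[tri(propan-2-yl)silyl]oxy}methyl)phenol
Conditions: TIPSCl, imidazole, CH2Cl2, 0 °C to rt
Reagents that add atoms: chlorotri(propan-2-yl)silane (TIPSCl), CC(C)[Si](Cl)(C(C)C)C(C)C
Why: Selective silyl ether formation is expected because the bulky chlorosilane reacts with the primary benzylic alcohol much faster than with the 2,6-disubstituted, hydrogen-bonded phenol, and an aryl silyl ether is the less stable isomer under the basic conditions.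

Step 6
Reactants: 8 dimethyl malonate; 9 3-methylbut-2-enoyl chloride
Product: 10 dimethyl 2-(3-methylbut-2-enoyl)propanedioate
Conditions: MgCl2, Et3N, MeCN, 0 °C; then slow addition of 9, 0 °C to rt; cold dilute aq. HCl
Reagents that add atoms: none
Why: In this Rathke C-acylation the MgCl2-chelated malonate enolate formed with Et3N should be acylated on carbon, and the more acidic acylmalonate is held as its MgCl2-derived chelate until acidic work-up.

Step 7
Reactants: 10 dimethyl 2-(3-methylbut-2-enoyl)propanedioate
Product: 11 dimethyl 2-(1-chloro-3-methylbut-2-en-1-ylidene)propanedioate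
Conditions: POCl3, n-Bu3N, toluene, 80 °C; ice-water quench
Reagents that add atoms: phosphoryl chloride, O=P(Cl)(Cl)Cl
Why: Deoxychlorination of the enol of a 1,3-dicarbonyl compound by POCl3 and a tertiary amine (vinylogous acid to vinylogous acid chloride) is the standard entry to β-chloroalkylidene malonates, and the two identical esters leave no alkene geometry to control.

Step 8
Reactants: 7 4-methoxy-2-(methoxymethoxy)-6-({[tri(propan-2-yl)silyl]oxy}methyl)phenol; 11 dimethyl 2-(1-chloro-3-methylbut-2-en-1-ylidene)propanedioate
Product: 12 dimethyl 2-{1-[4-methoxy-2-(methoxymethoxy)-6-({[tri(propan-2-yl)silyl]oxy}methyl)phenoxy]-3-methylbut-2-en-1-ylidene}propanedioate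
Conditions: NaH, THF/DMF, 0 °C; then 11, 0 °C to rt
Reagents that add atoms: none
Why: Nucleophilic vinylic substitution (addition–elimination) of the phenoxide at the β-carbon of the doubly activated chloroalkene should form the aryl vinyl ether, the weakly basic phenoxide adding faster than it deprotonates the γ-methyl groups.

Step 9
Reactants: 12 dimethyl 2-{1-[4-methoxy-2-(methoxymethoxy)-6-({[tri(propan-2-yl)silyl]oxy}methyl)phenoxy]-3-methylbut-2-en-1-ylidene}propanedioate
Product: 14 methyl 2-hydroxy-6-[4-methoxy-2-(methoxymethoxy)-6-({[tri(propan-2-yl)silyl]oxy}methyl)phenoxy]-4-methylbenzoate, via keto tautomer methyl 4-methyl-6-oxo-2-(ring A aryloxy)cyclohexa-1,3-diene-1-carboxylate 13 (not isolated)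
Conditions: KN(SiMe3)2 (1.1 equiv), THF (dilute), −78 °C to 0 °C; then AcOH
Reagents that add atoms: none
Why: Proposed new method: KN(SiMe3)2 should remove a proton from one of the two C4 methyl groups to give a pentadienyl anion delocalised into both esters, whose CH2 terminus (future C3) adds to the carbonyl carbon (future C2) of the ester lying cis to C5 across the C1=C6 bond; methoxide leaves, cyclohexadienone 13 is deprotonated at once, and the quench gives the chelated salicylate. The closest known reaction type is the vinylogous Dieckmann benzannulation (alternatively dienylketene six-electron electrocyclisation) of 2-(alk-2-enylidene)malonates to salicylates, which has not been shown for a member carrying an aryloxy leaving group at C6. Ring B closes by a six-membered exo-trig acyl substitution that aromatisation makes irreversible. No stereocentre arises and no alkene geometry has to be set, since C4 carries two methyl groups and C1 two identical esters. The step needs γ-deprotonation to outrun addition–elimination at C6 with loss of the ring A phenoxide; the bulky non-nucleophilic base at −78 °C and the CH2OSi(iPr)3 and OCH2OCH3 groups flanking the aryloxy oxygen shield C6. The silyl ether and MOM acetal are inert to the amide base, and C3-onto-C2 is the only cyclisation that is geometrically available.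

Step 10
Reactants: 14 methyl 2-hydroxy-6-[4-methoxy-2-(methoxymethoxy)-6-({[tri(propan-2-yl)silyl]oxy}methyl)phenoxy]-4-methylbenzoate
Product: 15 methyl 2-hydroxy-6-[2-(hydroxymethyl)-4-methoxy-6-(methoxymethoxy)phenoxy]-4-methylbenzoate
Conditions: HF·pyridine, pyridine, THF, 0 °C to rt
Reagents that add atoms: none
Why: Fluoride-mediated Si–O cleavage (desilylation) under buffered, non-basic conditions should free the primary alcohol without forming an alkoxide that could lactonise onto the ring B ester, and it leaves the MOM acetal intact.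

Step 11
Reactants: 15 methyl 2-hydroxy-6-[2-(hydroxymethyl)-4-methoxy-6-(methoxymethoxy)phenoxy]-4-methylbenzoate; 16 hexadecanoyl chloride (palmitoyl chloride)
Product: 17 methyl 2-{2-[(hexadecanoyloxy)methyl]-4-methoxy-6-(methoxymethoxy)phenoxy}-6-hydroxy-4-methylbenzoate
Conditions: pyridine, CH2Cl2, −20 °C to 0 °C
Reagents that add atoms: none
Why: Esterification of the primary benzylic alcohol by the acid chloride should be faster than acylation of the ring B phenol, which is deactivated by its hydrogen bond to the ortho ester carbonyl, while the ring A phenol is still masked.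

Step 12
Reactants: 17 methyl 2-{2-[(hexadecanoyloxy)methyl]-4-methoxy-6-(methoxymethoxy)phenoxy}-6-hydroxy-4-methylbenzoate
Product: 18 betaethrin E (methyl 2-{2-[(hexadecanoyloxy)methyl]-6-hydroxy-4-methoxyphenoxy}-6-hydroxy-4-methylbenzoate)
Conditions: ZnBr2, n-PrSH, CH2Cl2, 0 °C to rt
Reagents that add atoms: none
Why: In this Lewis acid-assisted acetal cleavage ZnBr2 activates the MOM ether and the thiol traps the methoxymethyl cation, so the phenol should be released quickly without hydrolysis or transesterification of either ester and without alkylation of the electron-rich ring A.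

**Compound list**

1 | 2-hydroxy-4-methoxybenzaldehyde | COc1ccc(C=O)c(O)c1 | starting material
2 | 4-methoxy-2-(methoxymethoxy)benzaldehyde | COCOc1cc(OC)ccc1C=O | intermediate
3 | 4-methoxy-2-(methoxymethoxy)phenyl formate | COCOc1cc(OC)ccc1OC=O | intermediate (not isolated)
4 | 4-methoxy-2-(methoxymethoxy)phenol | COCOc1cc(OC)ccc1O | intermediate
5 | 2-hydroxy-5-methoxy-3-(methoxymethoxy)benzaldehyde | COCOc1cc(OC)cc(C=O)c1O | intermediate
6 | 2-(hydroxymethyl)-4-methoxy-6-(methoxymethoxy)phenol | COCOc1cc(OC)cc(CO)c1O | intermediate
7 | 4-methoxy-2-(methoxymethoxy)-6-({[tri(propan-2-yl)silyl]oxy}methyl)phenol | COCOc1cc(OC)cc(CO[Si](C(C)C)(C(C)C)C(C)C)c1O | intermediate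
8 | dimethyl malonate | COC(=O)CC(=O)OC | starting material
9 | 3-methylbut-2-enoyl chloride | CC(C)=CC(=O)Cl | starting material
10 | dimethyl 2-(3-methylbut-2-enoyl)propanedioate | COC(=O)C(C(=O)OC)C(=O)C=C(C)C | intermediate
11 | dimethyl 2-(1-chloro-3-methylbut-2-en-1-ylidene)propanedioate | COC(=O)C(C(=O)OC)=C(Cl)C=C(C)C | intermediate
12 | dimethyl 2-{1-[4-methoxy-2-(methoxymethoxy)-6-({[tri(propan-2-yl)silyl]oxy}methyl)phenoxy]-3-methylbut-2-en-1-ylidene}propanedioate | COC(=O)C(C(=O)OC)=C(C=C(C)C)Oc1c(CO[Si](C(C)C)(C(C)C)C(C)C)cc(OC)cc1OCOC | intermediate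
13 | methyl 2-[4-methoxy-2-(methoxymethoxy)-6-({[tri(propan-2-yl)silyl]oxy}methyl)phenoxy]-4-methyl-6-oxocyclohexa-1,3-diene-1-carboxylate | COC(=O)C1=C(Oc2c(CO[Si](C(C)C)(C(C)C)C(C)C)cc(OC)cc2OCOC)C=C(C)CC1=O | intermediate (not isolated)
14 | methyl 2-hydroxy-6-[4-methoxy-2-(methoxymethoxy)-6-({[tri(propan-2-yl)silyl]oxy}methyl)phenoxy]-4-methylbenzoate | COC(=O)c1c(O)cc(C)cc1Oc1c(CO[Si](C(C)C)(C(C)C)C(C)C)cc(OC)cc1OCOC | intermediate
15 | methyl 2-hydroxy-6-[2-(hydroxymethyl)-4-methoxy-6-(methoxymethoxy)phenoxy]-4-methylbenzoate | COC(=O)c1c(O)cc(C)cc1Oc1c(CO)cc(OC)cc1OCOC | intermediate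
16 | hexadecanoyl chloride (palmitoyl chloride) | CCCCCCCCCCCCCCCC(=O)Cl | starting material
17 | methyl 2-{2-[(hexadecanoyloxy)methyl]-4-methoxy-6-(methoxymethoxy)phenoxy}-6-hydroxy-4-methylbenzoate | COC(=O)c1c(O)cc(C)cc1Oc1c(COC(=O)CCCCCCCCCCCCCCC)cc(OC)cc1OCOC | intermediate
18 | betaethrin E | CCCCCCCCCCCCCCCC(=O)OCc1cc(OC)cc(O)c1Oc1cc(C)cc(O)c1C(=O)OC | target

**Step count**

Total steps: 12. Longest linear sequence: 10 (steps 1–5, then 8–12); steps 6 and 7 form the short second branch.

**Steps most likely to fail**

Step 9. The doubly ester-stabilised pentadienyl anion may be too unreactive to acylate itself, or base or anion may attack C6 and expel the ring A phenoxide. The fallback abandons the benzannulation for a cross-coupling with a preformed ring B; it sets out from phenol 7 and comes back at 14. Commercial methyl 2,6-dihydroxy-4-methylbenzoate would be monobenzylated (BnBr, K2CO3, acetone) to methyl 2-(benzyloxy)-6-hydroxy-4-methylbenzoate F1 and triflated (Tf2O, pyridine, CH2Cl2) to methyl 2-(benzyloxy)-4-methyl-6-{[(trifluoromethyl)sulfonyl]oxy}benzoate F2. A Buchwald–Hartwig-type C–O coupling of F2 and 7 (Pd(OAc)2, 2-di-tert-butylphosphino-2',4',6'-triisopropylbiphenyl, K3PO4, toluene, 100 °C) should give methyl 2-(benzyloxy)-6-[4-methoxy-2-(methoxymethoxy)-6-({[tri(propan-2-yl)silyl]oxy}methyl)phenoxy]-4-methylbenzoate F3. Hydrogenolysis (H2, Pd/C, EtOAc) would then free the ring B phenol and give 14.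

Step 7. Under hot POCl3 the dienol may cyclise by oxa-Michael addition onto its isopropylidene terminus or polymerise before chloride is transferred. The fallback avoids the acylmalonate altogether and builds the leaving group at C6 from a ketene dithioacetal; it sets out from dimethyl malonate 8 and comes back at 12. Malonate 8 with CS2, K2CO3 and MeI in DMF should give dimethyl 2-[bis(methylsulfanyl)methylidene]propanedioate F4. Conjugate addition–elimination of 2-methylprop-1-enylmagnesium bromide (CuBr·SMe2 cat., THF, −40 °C) would replace one methylsulfanyl group to give dimethyl 2-[3-methyl-1-(methylsulfanyl)but-2-en-1-ylidene]propanedioate F5. Oxidation with mCPBA (2 equiv, CH2Cl2, 0 °C) should give dimethyl 2-[1-(methanesulfonyl)-3-methylbut-2-en-1-ylidene]propanedioate F6, and the phenoxide of 7 (NaH, THF/DMF) would displace methanesulfinate to give 12.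

Step 8. Addition of the 2,6-disubstituted phenoxide may be slow enough that γ-deprotonation and self-condensation of 11 take over. The fallback couples a smaller, planar phenoxide and introduces the silyl group afterwards; it sets out from aldehyde 5 (with 11) and comes back at 12. The phenoxide of 5 (NaH, THF/DMF, 0 °C) and 11 should give dimethyl 2-{1-[2-formyl-4-methoxy-6-(methoxymethoxy)phenoxy]-3-methylbut-2-en-1-ylidene}propanedioate F7. Luche reduction of the aldehyde (NaBH4, CeCl3·7H2O, MeOH/THF, −78 °C), which should spare the push–pull alkene, would give dimethyl 2-{1-[2-(hydroxymethyl)-4-methoxy-6-(methoxymethoxy)phenoxy]-3-methylbut-2-en-1-ylidene}propanedioate F8. Silylation (TIPSCl, imidazole, CH2Cl2), now with no competing phenol, would give 12.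

**Further compounds**

F1 | step 9 | methyl 2-(benzyloxy)-6-hydroxy-4-methylbenzoate | COC(=O)c1c(O)cc(C)cc1OCc1ccccc1
F2 | step 9 | methyl 2-(benzyloxy)-4-methyl-6-{[(trifluoromethyl)sulfonyl]oxy}benzoate | COC(=O)c1c(OCc2ccccc2)cc(C)cc1OS(=O)(=O)C(F)(F)F
F3 | step 9 | methyl 2-(benzyloxy)-6-[4-methoxy-2-(methoxymethoxy)-6-({[tri(propan-2-yl)silyl]oxy}methyl)phenoxy]-4-methylbenzoate | COC(=O)c1c(OCc2ccccc2)cc(C)cc1Oc1c(CO[Si](C(C)C)(C(C)C)C(C)C)cc(OC)cc1OCOC
F4 | step 7 | dimethyl 2-[bis(methylsulfanyl)methylidene]propanedioate | COC(=O)C(C(=O)OC)=C(SC)SC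
F5 | step 7 | dimethyl 2-[3-methyl-1-(methylsulfanyl)but-2-en-1-ylidene]propanedioate | COC(=O)C(C(=O)OC)=C(SC)C=C(C)C
F6 | step 7 | dimethyl 2-[1-(methanesulfonyl)-3-methylbut-2-en-1-ylidene]propanedioate | COC(=O)C(C(=O)OC)=C(C=C(C)C)S(C)(=O)=O
F7 | step 8 | dimethyl 2-{1-[2-formyl-4-methoxy-6-(methoxymethoxy)phenoxy]-3-methylbut-2-en-1-ylidene}propanedioate | COC(=O)C(C(=O)OC)=C(C=C(C)C)Oc1c(C=O)cc(OC)cc1OCOC
F8 | step 8 | dimethyl 2-{1-[2-(hydroxymethyl)-4-methoxy-6-(methoxymethoxy)phenoxy]-3-methylbut-2-en-1-ylidene}propanedioate | COC(=O)C(C(=O)OC)=C(C=C(C)C)Oc1c(CO)cc(OC)cc1OCOC
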